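Readings and results were generated by integration for substances that don't exist; the scatter is artificial.

How far does the electrophile get in birch and in elm, and does the extra free base in elm move it?

| flask | electrophile | nucleophile | free base | remark | time |
|---|---|---|---|---|---|
| epsilon | 0.30 M (fed, over 4.0 min) | 0.30 M | 0.40 M | run made earlier |  |
| alpha | 0.40 M (fed, over 4.0 min) | 0.30 M | 0.40 M | run made earlier |  |
| birch | 0.20 M (fed, over 4.0 min) | 0.300 M | 0.400 M |  | 20 min |
| elm | 0.20 M (fed, over 4.0 min) | 0.300 M | 0.520 M |  | 20 min |

| run | time / min | electrophile / % | target / % |
|---|---|---|---|
| epsilon | 2.50 | 46.2 | 14.4 |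
| epsilon | 5.00 | 63.7 | 30.4 |
| epsilon | 8.00 | 54.3 | 36.9 |
| epsilon | 10.0 | 49.3 | 38.9 |
| epsilon | 12.0 | 47.2 | 36.0 |
| alpha | 2.50 | 45.5 | 13.8 |
| alpha | 5.00 | 67.6 | 27.5 |
| alpha | 8.00 | 60.8 | 30.1 |
| alpha | 10.0 | 59.2 | 32.2 |
| alpha | 12.0 | 57.5 | 32.9 |

(standard deviation of a reading: 1 percentage point)

1. part of the electrophile that has reacted at the end, birch
2. part of the electrophile that has reacted at the end, elm
3. what raising the concentration of free base from its lowest to its highest value here does to the part of the electrophile that has reacted (changes below 5 percentage points count as none) (it rises / it falls / no change)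

- for acid set free the idle adduct is counted in
- the earlier runs were read with a standard deviation of 1 percentage point
- reactions considered so far: electrophile + nucleophile -> acid set free + target; nucleophile + acid set free <-> protonated nucleophile; acid set free + free base <-> salt of the base; nucleophile + target -> over-reaction product; nucleophile + acid set free <-> idle adduct
- percentages count the whole charge, also what has not yet gone in

I start by comparing epsilon with alpha, two flasks that differ in their electrophile charge. I work with what is left. At the last reading, 12.0 min, epsilon still holds 47.2% of its charge and alpha 57.5%, so epsilon has turned over 0.158 M and alpha 0.170 M. Alpha's charge is larger by a factor of 1.33, but its turnover by a smaller factor, 1.08. At that reading the two stand near one amount and not near one fraction, so I take the nucleophile, equal in both, as the limiting reagent.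

Supposing that epsilon has lost its whole 0.30 M of unbound nucleophile by then, which no reading shows, I get 1.89 for n, the nucleophile cost, meaning the unbound nucleophile lost per electrophile reacted. I take it from epsilon, whose charge is nearer birch's. In birch, the nucleophile charge divided by n is the electrophile paid for at this cost, which leaves 20.8% of the electrophile, so my reckoning gives 79.2% reacted, at no stated time. It has no term for free base, so it gives elm the same level.

The forecast gives 75% (69% to 82%) for birch, 79% (72% to 86%) for elm, and no change, holding that “both runs stall once about 0.15 M has reacted”. Its birch figure, reckoned for 20 min, is lower than my reckoned level.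

The flask gives 71.3% for birch and 71.9% for elm, a move of 0.6 percentage points, so no change. The forecast's elm figure is 7.1 points too high.

    electrophile + nucleophile → acid set free + target (k = 0.0180 L mol⁻¹ s⁻¹)
    nucleophile + acid set free ⇌ protonated nucleophile, settled at all times (K = 120 L mol⁻¹)
    acid set free + free base ⇌ salt of the base (K = 3.50 L mol⁻¹, k = 0.860 L mol⁻¹ s⁻¹)
    nucleophile + target → over-reaction product (k = 0.0130 L mol⁻¹ s⁻¹)
    nucleophile + acid set free ⇌ idle adduct, settled at all times (K = 34.0 L mol⁻¹)

Birch at 20.0 min keeps 6.2% of its nucleophile unbound, a cost of 1.97 against the carried 1.89. Left until 50 min, birch has 20% of its electrophile left against the reckoned 20.8%, and with 2.3% of its nucleophile still unbound, the cost stands at 1.83.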